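**Retrosynthetic overview**
1. Ring B is closed last: the bond from the spiro carbon C6 to the ring B methylene C11 is made by a Claisen ring contraction of pyran 19, a 2-alkenyl-3,4-dihydro-2H-pyran fused to ring A through O1–C8a=C4a; this temporary pyran ring is consumed in the same step.
2. Enabling feature: C6 is C2 of the ring A cyclohexane-1,3-dione and carries the allyl unit C11H2–C10(R)=C9H of ring B (a 2-allyl-1,3-dione); tying C9 to the oxygen of the ring A carbonyl next to CMe2 gives the allyl vinyl ether of a [3,3] shift.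
3. Pyran 19 comes from ring A dione 6 and ketoester 11: Cu-bis(oxazoline) Michael addition and cyclodehydration set C4, cis-hydrogenation sets C2, and the ester is turned into the 6-methylhepta-1,5-dien-2-yl group.
4. Ring A (6) is made first from 2,4,6-trihydroxybenzoic acid: methylation of O-4, dearomatising C-trimethylation, loss of the carboxyl group.
5. Order of ring formation: ring A, then the temporary pyran, then ring B.

Key step: step 10

Assumption (step 6): the reversible hemiketal closure is taken to use the enol oxygen on the carbonyl carbon next to the gem-dimethyl carbon, which gives the cross-conjugated (2,5-cyclohexadienone-type) vinylogous ester.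

Pyran-stage compounds use chromene numbering (O1, C2, C3, C4, C4a, C5–C8, C8a).

Step 1
Reactants: 1 2,4,6-trihydroxybenzoic acid
Product: 2 benzyl 2,4,6-trihydroxybenzoate
Conditions: BnBr, KHCO3, DMF, rt
Reagents that add atoms: benzyl bromide, BrCc1ccccc1
Why: Carboxylate O-alkylation (SN2 esterification): hydrogencarbonate ionises only the carboxylic acid, so benzyl bromide esterifies it and leaves the three phenols free.

Step 2
Reactants: 2 benzyl 2,4,6-trihydroxybenzoate
Product: 3 benzyl 2,6-dihydroxy-4-methoxybenzoate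
Conditions: Me2SO4 (1.05 equiv), K2CO3, acetone, rt
Reagents that add atoms: dimethyl sulfate, COS(=O)(=O)OC
Why: Williamson ether synthesis, regioselective because the 2- and 6-hydroxyls are locked in hydrogen bonds to the ester carbonyl while the 4-hydroxyl is the most acidic and the only free one.

Step 3
Reactants: 3 benzyl 2,6-dihydroxy-4-methoxybenzoate
Product: 4 benzyl 4-methoxy-3,5,5-trimethyl-2,6-dioxocyclohex-3-ene-1-carboxylate
Conditions: MeI (3.3 equiv), t-BuOK, t-BuOH/THF, 0 °C to rt
Reagents that add atoms: iodomethane, CI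
Why: Alkylative dearomatisation of a phloroglucinol: the phenoxide is C-methylated at both ring carbons lying between O– and OMe and a third methyl on an already methylated carbon breaks the aromatic ring, the fixed 4-methoxy enol ether allowing only one gem-dimethyl carbon and the bulky alkoxide sparing the benzyl ester.

Step 4
Reactants: 4 benzyl 4-methoxy-3,5,5-trimethyl-2,6-dioxocyclohex-3-ene-1-carboxylate
Product: 6 5-methoxy-4,6,6-trimethylcyclohex-4-ene-1,3-dione, via keto acid 5 (not isolated)
Conditions: H2 (1 atm), Pd/C, EtOAc, rt, then 40 °C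
Reagents that add atoms: none
Why: Hydrogenolysis of the benzyl ester followed by decarboxylation of the β-keto acid, which is flanked by two carbonyls and should lose CO2 on gentle warming, under neutral conditions that leave the methyl enol ether and the tetrasubstituted push-pull alkene untouched.

Step 5
Reactants: 7 ethyl 3-bromo-2-oxopropanoate; 8 2-methylpropanal
Product: 11 ethyl (3E)-5-methyl-2-oxohex-3-enoate, via phosphonium bromide 9 (not isolated), via acyl ylide 10 (not isolated)
Conditions: PPh3, PhMe, rt; aq. Na2CO3, CH2Cl2; then 8, CH2Cl2, 40 °C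
Reagents that add atoms: none
Why: Wittig olefination of the aldehyde by the stabilised acyl ylide made in the flask, which should give the (E)-enone.

Step 6
Reactants: 6 5-methoxy-4,6,6-trimethylcyclohex-4-ene-1,3-dione; 11 ethyl (3E)-5-methyl-2-oxohex-3-enoate
Product: 13 ethyl (4R)-7-methoxy-6,8,8-trimethyl-5-oxo-4-(propan-2-yl)-5,8-dihydro-4H-chromene-2-carboxylate, via hemiketal 12 (not isolated)
Conditions: Cu(OTf)2/(R,R)-t-Bu-box (10 mol%), Et2O, rt; then TsOH (cat.), PhMe, 60 °C
Reagents that add atoms: none
Why: Enantioselective Michael addition of the enol of 6 to the 2-oxo-3-enoate chelated to divalent copper, in which the C2-symmetric bis(oxazoline) shields one enone face and so sets C4 (4S in 12; the ligand antipode serves if the sense of induction is the other one), followed by reversible hemiketal closure and acid-catalysed dehydration to the 4H-pyran.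

Step 7
Reactants: 13 ethyl (4R)-7-methoxy-6,8,8-trimethyl-5-oxo-4-(propan-2-yl)-5,8-dihydro-4H-chromene-2-carboxylate
Product: 14 ethyl (2R,4S)-7-methoxy-6,8,8-trimethyl-5-oxo-4-(propan-2-yl)-3,4,5,8-tetrahydro-2H-chromene-2-carboxylate
Conditions: H2 (1 atm), Pd/C, EtOAc, rt
Reagents that add atoms: none
Why: Heterogeneous syn-hydrogenation of the 2-alkoxyacrylate double bond from the face opposite to the 4-isopropyl group, which sits pseudo-axial to avoid allylic strain with the C5 carbonyl, so that C2 is set with the ester cis to isopropyl while the tetrasubstituted alkenes of ring A stay inert.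

Step 8
Reactants: 14 ethyl (2R,4S)-7-methoxy-6,8,8-trimethyl-5-oxo-4-(propan-2-yl)-3,4,5,8-tetrahydro-2H-chromene-2-carboxylate; 15 5-bromo-2-methylpent-2-ene
Product: 18 (2R,4S)-7-methoxy-6,8,8-trimethyl-2-(5-methylhex-4-enoyl)-4-(propan-2-yl)-2,3,4,8-tetrahydro-5H-chromen-5-one, via Grignard reagent 16 (not isolated), via Weinreb amide 17 (not isolated)
Conditions: MeNH(OMe)·HCl, i-PrMgCl, THF, −20 °C; then 16 (15, Mg, THF), −20 to 0 °C; aq. NH4Cl
Reagents that add atoms: N,O-dimethylhydroxylamine hydrochloride, CNOC.Cl (its atoms reach only intermediate 17); magnesium, [Mg] (its atom reaches only intermediate 16)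
Why: One-pot Weinreb ketone synthesis: the magnesium amide turns the ester into the N-methoxy-N-methylamide, whose chelated tetrahedral adduct with Grignard reagent 16 stops at the ketone, the doubly donor-substituted ring A carbonyl being far less electrophilic and C2 and C4 staying untouched.

Step 9
Reactants: 18 (2R,4S)-7-methoxy-6,8,8-trimethyl-2-(5-methylhex-4-enoyl)-4-(propan-2-yl)-2,3,4,8-tetrahydro-5H-chromen-5-one
Product: 19 (2R,4S)-7-methoxy-6,8,8-trimethyl-2-(6-methylhepta-1,5-dien-2-yl)-4-(propan-2-yl)-2,3,4,8-tetrahydro-5H-chromen-5-one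
Conditions: Ph3PCH3Br, KN(SiMe3)2, THF, −78 to 0 °C
Reagents that add atoms: methyltriphenylphosphonium bromide, C[P+](c1ccccc1)(c1ccccc1)c1ccccc1.[Br-]
Why: Wittig methylenation with the lithium-free ylide at low temperature, where addition to the ketone should be faster than enolisation so that C2 keeps its configuration, and the vinylogous-ester carbonyl of ring A does not react.

Step 10
Reactants: 19 (2R,4S)-7-methoxy-6,8,8-trimethyl-2-(6-methylhepta-1,5-dien-2-yl)-4-(propan-2-yl)-2,3,4,8-tetrahydro-5H-chromen-5-one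
Product: 20 (6R,7S)-3-methoxy-2,4,4-trimethyl-10-(4-methylpent-3-en-1-yl)-7-(propan-2-yl)spiro[5.5]undeca-2,9-diene-1,5-dione
Conditions: PhMe, 2,6-lutidine (cat.), 140 °C, sealed tube
Reagents that add atoms: none
Why: Claisen rearrangement: a concerted, suprafacial [3,3] shift in which the array C4a=C8a–O1–C2–C(R)=CH2 reorganises so that the exocyclic CH2 bonds to C4a while the O1–C2 bond breaks and C8a becomes the second ring A carbonyl. The closest known reaction types are the Claisen ring contraction of 2-alkenyl-3,4-dihydro-2H-pyrans to cyclohex-3-enyl ketones and the Claisen rearrangement of O-allyl enol ethers of cyclic 1,3-diones to 2,2-disubstituted diones. Ring B closes as a six-membered carbocycle by 6-endo bonding of the enol ether carbon to the far terminus of the allyl unit, through a boat-like, bicyclo[2.2.2]octane-shaped transition state that the pyran ring enforces. The new spiro stereocentre is controlled by C2: the bond forms on the face of C4a that carries the alkenyl group, so the C–O stereocentre is transferred 1,3 to carbon, and with the alkenyl group cis to isopropyl and O1 on the carbonyl carbon next to CMe2, isopropyl should end cis to the enone carbonyl as in the target. The step needs the [3,3] path to win over retro-oxa-[4+2] cleavage and over ionisation of the allylic C–O bond; the acyl group on the bond-forming enol carbon and the secondary allylic ether carbon lower the Claisen barrier, and a trace of base in a non-polar solvent keeps the ionic path closed.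

**Compound list**
1 | 2,4,6-trihydroxybenzoic acid | OC(=O)c1c(O)cc(O)cc1O | starting material
2 | benzyl 2,4,6-trihydroxybenzoate | O=C(OCc1ccccc1)c1c(O)cc(O)cc1O | intermediate
3 | benzyl 2,6-dihydroxy-4-methoxybenzoate | COc1cc(O)c(C(=O)OCc2ccccc2)c(O)c1 | intermediate
4 | benzyl 4-methoxy-3,5,5-trimethyl-2,6-dioxocyclohex-3-ene-1-carboxylate (drawn as the keto tautomer) | COC1=C(C)C(=O)C(C(=O)OCc2ccccc2)C(=O)C1(C)C | intermediate
5 | 4-methoxy-3,5,5-trimethyl-2,6-dioxocyclohex-3-ene-1-carboxylic acid | COC1=C(C)C(=O)C(C(O)=O)C(=O)C1(C)C | intermediate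
6 | 5-methoxy-4,6,6-trimethylcyclohex-4-ene-1,3-dione | COC1=C(C)C(=O)CC(=O)C1(C)C | intermediate
7 | ethyl 3-bromo-2-oxopropanoate (ethyl bromopyruvate) | CCOC(=O)C(=O)CBr | starting material
8 | 2-methylpropanal | CC(C)C=O | starting material
9 | (3-ethoxy-2,3-dioxopropyl)triphenylphosphonium bromide | CCOC(=O)C(=O)C[P+](c1ccccc1)(c1ccccc1)c1ccccc1.[Br-] | intermediate
10 | ethyl 2-oxo-3-(triphenyl-λ5-phosphanylidene)propanoate | CCOC(=O)C(=O)C=P(c1ccccc1)(c1ccccc1)c1ccccc1 | intermediate
11 | ethyl (3E)-5-methyl-2-oxohex-3-enoate | CCOC(=O)C(=O)/C=C/C(C)C | intermediate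
12 | ethyl (4S)-2-hydroxy-7-methoxy-6,8,8-trimethyl-5-oxo-4-(propan-2-yl)-3,4,5,8-tetrahydro-2H-chromene-2-carboxylate (both C2 epimers) | COC1=C(C)C(=O)C2=C(OC(O)(C(=O)OCC)C[C@H]2C(C)C)C1(C)C | intermediate
13 | ethyl (4R)-7-methoxy-6,8,8-trimethyl-5-oxo-4-(propan-2-yl)-5,8-dihydro-4H-chromene-2-carboxylate | COC1=C(C)C(=O)C2=C(OC(C(=O)OCC)=C[C@H]2C(C)C)C1(C)C | intermediate
14 | ethyl (2R,4S)-7-methoxy-6,8,8-trimethyl-5-oxo-4-(propan-2-yl)-3,4,5,8-tetrahydro-2H-chromene-2-carboxylate (2,4-cis) | COC1=C(C)C(=O)C2=C(O[C@@H](C(=O)OCC)C[C@H]2C(C)C)C1(C)C | intermediate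
15 | 5-bromo-2-methylpent-2-ene | CC(C)=CCCBr | starting material
16 | (4-methylpent-3-en-1-yl)magnesium bromide | CC(C)=CCC[Mg]Br | intermediate
17 | (2R,4S)-N,7-dimethoxy-N,6,8,8-tetramethyl-5-oxo-4-(propan-2-yl)-3,4,5,8-tetrahydro-2H-chromene-2-carboxamide | COC1=C(C)C(=O)C2=C(O[C@@H](C(=O)N(C)OC)C[C@H]2C(C)C)C1(C)C | intermediate
18 | (2R,4S)-7-methoxy-6,8,8-trimethyl-2-(5-methylhex-4-enoyl)-4-(propan-2-yl)-2,3,4,8-tetrahydro-5H-chromen-5-one | COC1=C(C)C(=O)C2=C(O[C@@H](C(=O)CCC=C(C)C)C[C@H]2C(C)C)C1(C)C | intermediate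
19 | (2R,4S)-7-methoxy-6,8,8-trimethyl-2-(6-methylhepta-1,5-dien-2-yl)-4-(propan-2-yl)-2,3,4,8-tetrahydro-5H-chromen-5-one (2,4-cis) | COC1=C(C)C(=O)C2=C(O[C@@H](C(=C)CCC=C(C)C)C[C@H]2C(C)C)C1(C)C | intermediate
20 | (6R,7S)-3-methoxy-2,4,4-trimethyl-10-(4-methylpent-3-en-1-yl)-7-(propan-2-yl)spiro[5.5]undeca-2,9-diene-1,5-dione | COC1=C(C)C(=O)[C@]2(CC(CCC=C(C)C)=CC[C@H]2C(C)C)C(=O)C1(C)C | target

**Totals**
Total step count: 10. Longest linear sequence: 9 steps (steps 1–4 and 6–10; step 5 is the side branch).

**Three steps most likely to fail**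

Step 6. The pyran annulation may take the other enol oxygen (wrong regiochemistry of hemiketal closure), which would feed the rearrangement into the epimeric spiro series. The fallback uses that regioisomer productively, because a pyran with its oxygen on the other carbonyl carbon and its 2-substituent trans to isopropyl converges on the same spiro configuration. It sets out from 6 (with 11) and returns to the route at 20. The same Michael addition would give the hemiketal ethyl (4S)-2-hydroxy-7-methoxy-6,6,8-trimethyl-5-oxo-4-(propan-2-yl)-3,4,5,6-tetrahydro-2H-chromene-2-carboxylate F1 and, after dehydration, ethyl (4R)-7-methoxy-6,6,8-trimethyl-5-oxo-4-(propan-2-yl)-5,6-dihydro-4H-chromene-2-carboxylate F2. Hydrogenation should give the cis ester ethyl (2R,4S)-7-methoxy-6,6,8-trimethyl-5-oxo-4-(propan-2-yl)-3,4,5,6-tetrahydro-2H-chromene-2-carboxylate F3. NaOEt in EtOH should then equilibrate C2 to the trans ester ethyl (2S,4S)-7-methoxy-6,6,8-trimethyl-5-oxo-4-(propan-2-yl)-3,4,5,6-tetrahydro-2H-chromene-2-carboxylate F4 (ester equatorial, isopropyl pseudo-axial). The one-pot ketone synthesis through (2S,4S)-N,7-dimethoxy-N,6,6,8-tetramethyl-5-oxo-4-(propan-2-yl)-3,4,5,6-tetrahydro-2H-chromene-2-carboxamide F5 gives (2S,4S)-7-methoxy-6,6,8-trimethyl-2-(5-methylhex-4-enoyl)-4-(propan-2-yl)-2,3,4,6-tetrahydro-5H-chromen-5-one F6. Methylenation gives (2S,4S)-7-methoxy-6,6,8-trimethyl-2-(6-methylhepta-1,5-dien-2-yl)-4-(propan-2-yl)-2,3,4,6-tetrahydro-5H-chromen-5-one F7, and the same thermal [3,3] shift leads to 20.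

Step 10. Cycloreversion (retro-oxa-[4+2]) to the isobutylidene dione and the triene, or heterolysis of the allylic C–O bond, may compete at the temperature of the rearrangement and erode the stereochemical relay. The fallback forms the same bond by a different mechanism at room temperature. It sets out from 19 and returns at 20: Pd(PPh3)4 (zerovalent palladium) in THF should effect the known O-to-C allyl transposition of allyl enol ethers of 1,3-diones through a π-allyl/enolate pair that recloses at carbon at the unsubstituted allyl terminus. The spiro centre is then set under substrate control instead of by the sigmatropic relay, so the epimer, if formed, would have to be removed by chromatography.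

Step 9. Enolisation of the α-alkoxy ketone by the ylide may epimerise C2, which would invert the spiro centre after the rearrangement. The fallback replaces the Wittig reaction by a non-basic addition and a separate elimination (Peterson olefination). It sets out from 18 and returns at 19: Me3SiCH2MgCl with CeCl3 in THF at −78 °C should add to the ketone without enolisation to give (2R,4S)-2-[2-hydroxy-6-methyl-1-(trimethylsilyl)hept-5-en-2-yl]-7-methoxy-6,8,8-trimethyl-4-(propan-2-yl)-2,3,4,8-tetrahydro-5H-chromen-5-one F8 (both carbinol epimers), and KH in THF then eliminates to 19.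

**Further compounds**
F1 | step 6 | ethyl (4S)-2-hydroxy-7-methoxy-6,6,8-trimethyl-5-oxo-4-(propan-2-yl)-3,4,5,6-tetrahydro-2H-chromene-2-carboxylate | COC1=C(C)C2=C([C@H](C(C)C)CC(O)(C(=O)OCC)O2)C(=O)C1(C)C
F2 | step 6 | ethyl (4R)-7-methoxy-6,6,8-trimethyl-5-oxo-4-(propan-2-yl)-5,6-dihydro-4H-chromene-2-carboxylate | COC1=C(C)C2=C([C@H](C(C)C)C=C(C(=O)OCC)O2)C(=O)C1(C)C
F3 | step 6 | ethyl (2R,4S)-7-methoxy-6,6,8-trimethyl-5-oxo-4-(propan-2-yl)-3,4,5,6-tetrahydro-2H-chromene-2-carboxylate | COC1=C(C)C2=C([C@H](C(C)C)C[C@H](C(=O)OCC)O2)C(=O)C1(C)C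
F4 | step 6 | ethyl (2S,4S)-7-methoxy-6,6,8-trimethyl-5-oxo-4-(propan-2-yl)-3,4,5,6-tetrahydro-2H-chromene-2-carboxylate | COC1=C(C)C2=C([C@H](C(C)C)C[C@@H](C(=O)OCC)O2)C(=O)C1(C)C
F5 | step 6 | (2S,4S)-N,7-dimethoxy-N,6,6,8-tetramethyl-5-oxo-4-(propan-2-yl)-3,4,5,6-tetrahydro-2H-chromene-2-carboxamide | COC1=C(C)C2=C([C@H](C(C)C)C[C@@H](C(=O)N(C)OC)O2)C(=O)C1(C)C
F6 | step 6 | (2S,4S)-7-methoxy-6,6,8-trimethyl-2-(5-methylhex-4-enoyl)-4-(propan-2-yl)-2,3,4,6-tetrahydro-5H-chromen-5-one | COC1=C(C)C2=C([C@H](C(C)C)C[C@@H](C(=O)CCC=C(C)C)O2)C(=O)C1(C)C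
F7 | step 6 | (2S,4S)-7-methoxy-6,6,8-trimethyl-2-(6-methylhepta-1,5-dien-2-yl)-4-(propan-2-yl)-2,3,4,6-tetrahydro-5H-chromen-5-one | COC1=C(C)C2=C([C@H](C(C)C)C[C@@H](C(=C)CCC=C(C)C)O2)C(=O)C1(C)C
F8 | step 9 | (2R,4S)-2-[2-hydroxy-6-methyl-1-(trimethylsilyl)hept-5-en-2-yl]-7-methoxy-6,8,8-trimethyl-4-(propan-2-yl)-2,3,4,8-tetrahydro-5H-chromen-5-one | COC1=C(C)C(=O)C2=C(O[C@@H](C(O)(C[Si](C)(C)C)CCC=C(C)C)C[C@H]2C(C)C)C1(C)C
F0 | step 10 | none | none
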